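All runs come from a simulation for an exercise; noise was put on by code.

Electrophile plus target should stay at the charge if nothing else forms, and at the last readings the two sum to 97.5% in teal and 99.3% in green. The loss of electrophile is therefore mostly target.

common to all: gas 55 mM (held)
- teal: electrophile 0.70 M; run made earlier
- green: electrophile 1.1 M; run made earlier
- flask: electrophile 0.50 M; time 80 min

| run | time / min | electrophile / % | target / % |
|---|---|---|---|
| teal | 5.00 | 98.9 | 0.4 |
| teal | 8.00 | 97.8 | 1.6 |
| teal | 12.0 | 96.2 | 2.7 |
| teal | 20.0 | 94.2 | 6.1 |
| teal | 30.0 | 91.5 | 7.6 |
| teal | 40.0 | 87.2 | 10.3 |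
| teal | 60.0 | 81.1 | 16.4 |
| green | 5.00 | 99.4 | 0.9 |
| green | 8.00 | 98.9 | 2.0 |
| green | 12.0 | 98.2 | 2.6 |
| green | 20.0 | 96.1 | 3.9 |
| green | 30.0 | 92.9 | 6.3 |
| green | 40.0 | 90.6 | 8.9 |
| green | 60.0 | 87.4 | 11.9 |

(readings scatter by 0.5 percentage points)

- at the start none of the gas is in solution
- the earlier runs do not show how much of nucleophile is bound; that part of a forecast is a guess

- part of the electrophile that has reacted at 80 min
- share of the unused nucleophile that is free and not bound as protonated nucleophile, at 80 min

Column against column, green, with the larger charge, has lost less of its electrophile by 60.0 min: 12.6% against 18.9% in teal. So a first-order constant read from either run belongs to that charge and does not carry over. Multiplying by the charge C gives the charge-scaled constant, F = C·ln(charged/left)/t. The last rows give 2.44 mM min⁻¹ for teal and 2.47 mM min⁻¹ for green, nearly the same.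

My reckoning takes the end state as electrophile gone and the approach as pseudo-first-order, with constant F/C. The mean, 2.46 mM min⁻¹, is the charge-scaled constant. For the flask it gives 32.5% reacted at 80 min. The runs do not show how much nucleophile is bound, so the free share stays a guess.

The forecast, on the view that “the reaction looks zero order”, gives 33% reacted and 50% free, a slightly different figure for c by a different rule. The flask gives 29.6% and 10.8%.

    nucleophile + acid set free ⇌ protonated nucleophile, settled at all times (K = 9100 M⁻¹)
    gas ⇌ nucleophile, rate k2*(csat - [nucleophile]) (kL = 0.103 min⁻¹)
    nucleophile + target → over-reaction product (k = 0.119 M⁻¹ min⁻¹)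
    electrophile + nucleophile → acid set free + target (k = 0.280 M⁻¹ min⁻¹)

The flask's own F is 2.19 mM min⁻¹, lower than the mean from the runs. At 80 min the flask's nucleophile has a half-life of 7.0 min by its step with electrophile, short against the time, and the transfer of gas, taken by itself, has a half-time of 6.73 min, a time of like size; in the flask at that moment free nucleophile stands at 0.0178 M beside 0.147 M protonated.

For the neighbour flask with 0.30 M of electrophile, F gives 48.1% reacted. The computed neighbour reaches 39.0%, so its F is lower again, 1.85 mM min⁻¹.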